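**Plan**
1. Retrosynthetic cuts, last to first: C8=C17 (ketone methylenation), C13=C14 (olefination of a C13 methyl ketone), C9–C11 (addition of a four-carbon ketal Grignard reagent to a C9 ketone), C4–C18 (aldol with formaldehyde), then C1–C10 and C4–C5 together (Diels–Alder).
2. Enabling feature: ring B carries functionality on C6, C7, C8 and C9 around H5 and the C10 methyl. This is the imprint of 2-methoxy-6-methyl-1,4-benzoquinone that has reacted at its methyl-bearing alkene (C5=C10). C1–C4 of ring A, with the C4 methyl, are the diene carbons of a 3-silyloxypenta-1,3-diene.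
3. Forward: quinone (ring B) plus diene give ring A in one enantioselective [4+2] step. C5 is then inverted and the side chain is added to the C9 carbonyl. Ring A is taken through its 1-en-3-one to the C4 quaternary centre and deoxygenated at C3. Ring B is transposed to the 6-en-8-one and deoxygenated at C9, and the enoate and the exocyclic methylene are installed last.
4. Stereochemistry: C10 from the chiral titanium binaphtholate in the cycloaddition; C5 by equilibration next to the C6 carbonyl; C4 and C9 by substrate control (new bonds form anti to the C10 methyl); 13E from the olefination.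

Key step: step 3

Remark on numbering: labdane numbering is used throughout (decalin C1–C10, side chain C11–C16 on C9, C17 on C8, C18 = CH2O on C4, C20 = methyl on C10); "cis/trans to C20" gives the face of a group relative to the C10 methyl.
Assumption: the sense of induction of TiCl2[(R)-binaphtholate] with this quinone cannot be derived with certainty; the (R)-ligand is written, and the (S)-ligand would be used if the first run shows the opposite sense.

**Step 1**
Reactants: 1 2-methoxy-6-methylphenol
Product: 2 2-methoxy-6-methyl-1,4-benzoquinone
Conditions: (KSO3)2NO (2.2 equiv), KH2PO4 (aq), acetone/H2O, 0 °C → rt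
Reagents that add atoms: potassium nitrosodisulfonate, [K+].[K+].[O-]S(=O)(=O)N([O])S(=O)(=O)[O-]
Why: Teuber oxidation, in which the phenoxyl radical is trapped by a second equivalent of the nitroxyl at the free para position (both ortho positions are blocked) and collapses to the para-quinone.

**Step 2**
Reactants: 3 pent-1-en-3-one
Product: 4 (Z)-3-(tert-butyldimethylsilyloxy)penta-1,3-diene
Conditions: t-BuMe2SiOTf, Et3N, Et2O, 0 °C
Reagents that add atoms: tert-butyldimethylsilyl trifluoromethanesulfonate, CC(C)(C)[Si](C)(C)OS(=O)(=O)C(F)(F)F
Why: Soft enolisation of the ethyl ketone with silyl triflate and amine gives the cross-conjugated silyl dienol ether, the Z isomer (methyl cis to oxygen, trans to the vinyl group) being favoured by allylic strain.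

**Step 3**
Reactants: 2 2-methoxy-6-methyl-1,4-benzoquinone; 4 (Z)-3-(tert-butyldimethylsilyloxy)penta-1,3-diene
Product: 5 cis-fused cycloadduct
Conditions: (R)-BINOL (0.2 equiv), TiCl2(OiPr)2 (0.2 equiv), 4 Å MS, CH2Cl2/toluene, −78 → −30 °C
Reagents that add atoms: none
Why: TiCl2[(R)-binaphtholate] should bind 2 as a chelate through the carbonyl flanked by the methoxy and methyl carbons (C9) and the methoxy oxygen, so that the methyl-bearing alkene is activated with C5 (β to the bound carbonyl) as its electrophilic end, and the diene adds in a concerted, asynchronous, endo [4+2] process in which its enol ether terminus C4 bonds to C5 ahead of the C1–C10 bond. The closest known reaction type is the Diels–Alder reaction of 1,4-quinones with oxygenated dienes under chiral titanium diolate catalysis, combined with the chelation-controlled orientation known for 2-alkoxyquinones with bidentate Lewis acids. Ring A closes as a six-membered carbocycle by intermolecular [4+2] annulation onto the preformed quinone ring B, both new σ bonds going to one face of the C5=C10 alkene. C10 is set by the binaphthol ligand, which leaves one face of the chelated quinone open; C5 follows from suprafacial addition to the ring alkene (cis fusion) and C4 from the endo approach of the diene with its methyl group pointing outward, and these two centres are corrected or erased in steps 4 and 7. The step needs site, regio- and face selectivity: the methoxy group turns its own alkene into an unreactive vinylogous ester, chelation holds the Lewis acid on C9=O instead of the more basic vinylogous ester carbonyl C6=O (where a monodentate acid would sit and reverse the polarisation), and the 3-silyloxy group makes C4 the nucleophilic diene terminus, which also joins the two less hindered carbons first.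

**Step 4**
Reactants: 5 cis-fused cycloadduct
Product: 6 trans-fused ene-dione
Conditions: DBU (0.2 equiv), CH2Cl2, rt, N2
Reagents that add atoms: none
Why: Reversible enolisation α to the C6 carbonyl (C10 is quaternary and cannot epimerise) should lead to the trans-fused isomer, in which the nearly planar ene-dione ring gives the axial C10 methyl no 1,3-diaxial partners in ring B and the C4 methyl is pseudo-equatorial; thermodynamic epimerisation of cis-fused quinone cycloadducts with one angular methyl is a known reaction type.

**Step 5**
Reactants: 6 trans-fused ene-dione; 7 2-(2-bromoethyl)-2-methyl-1,3-dioxolane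
Product: 10 C9 tertiary acetate, via Grignard reagent 8 (not isolated), via magnesium alkoxide 9 (not isolated)
Conditions: 7, Mg, THF, rt; CeCl3, THF, −78 °C; 6, −78 → −40 °C; then Ac2O, DMAP (cat.), → 0 °C
Reagents that add atoms: acetic anhydride, CC(=O)OC(C)=O
Why: CeCl3-promoted Grignard 1,2-addition followed by O-acylation of the alkoxide, in which the C9 ketone is the more electrophilic carbonyl (C6=O is a vinylogous ester) and can chelate the metal with the C8 methoxy group, the weakly basic cerium-activated reagent leaves H5 and the silyl enol ether untouched, and the new C9 centre (attack anti to C20 expected) is erased in step 15.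

**Step 6**
Reactants: 10 C9 tertiary acetate
Product: 11 ring A enone
Conditions: Pd(OAc)2 (1.1 equiv), MeCN, 40 °C
Reagents that add atoms: none
Why: Saegusa–Ito oxidation, in which the palladium enolate formed from the C2=C3 silyl enol ether can eliminate β-hydride only from C1, so the 1-en-3-one results and C4 becomes the only enolisable position of the ring A ketone.

**Step 7**
Reactants: 11 ring A enone
Product: 13 C4 hydroxymethyl enone, via lithium dienolate 12 (not isolated)
Conditions: LiN(SiMe3)2 (1.1 equiv), THF, −78 °C; CH2O (monomeric, THF), −78 °C; AcOH quench at −78 °C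
Reagents that add atoms: formaldehyde, C=O
Why: Aldol addition of the cross-conjugated lithium dienolate to formaldehyde, in which the ketone α′-hydrogen at C4 is the most acidic site (H5 belongs to a vinylogous ester, the acetate is less acidic still) and, on the trans-fused dienolate, the electrophile should enter C4 anti to the axial C10 methyl, placing C18 trans and the C4 methyl cis to C20 as in the target.

**Step 8**
Reactants: 13 C4 hydroxymethyl enone
Product: 14 C18 silyl ether
Conditions: t-BuMe2SiCl, imidazole, DMF, rt
Reagents that add atoms: tert-butyldimethylsilyl chloride, CC(C)(C)[Si](C)(C)Cl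
Why: Silylation of the primary alcohol blocks retro-aldol cleavage of the β-hydroxy ketone and keeps O18 distinct from the C3 hydroxyl made in step 10.

**Step 9**
Reactants: 14 C18 silyl ether
Product: 15 saturated C3 ketone
Conditions: H2 (1 atm), Pd/C, EtOAc, rt
Reagents that add atoms: none
Why: Heterogeneous hydrogenation saturates the disubstituted C1=C2 enone alkene, while the push-pull alkene of the ring B vinylogous ester is not reduced under these mild conditions.

**Step 10**
Reactants: 15 saturated C3 ketone
Product: 16 C3 alcohol
Conditions: NaBH4, MeOH, 0 °C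
Reagents that add atoms: none
Why: Borohydride reduces the saturated C3 ketone but not the electron-rich vinylogous ester carbonyl or the acetate; the new C3 centre (equatorial alcohol expected) is removed in step 12.

**Step 11**
Reactants: 16 C3 alcohol
Product: 17 C3 imidazolylthiocarbonate
Conditions: 1,1'-thiocarbonyldiimidazole, DMAP, toluene, 80 °C
Reagents that add atoms: 1,1'-thiocarbonyldiimidazole, S=C(n1ccnc1)n1ccnc1
Why: Thioacylation of the only free hydroxyl prepares the secondary C3–O bond for Barton–McCombie cleavage.

**Step 12**
Reactants: 17 C3 imidazolylthiocarbonate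
Product: 18 C3-deoxy vinylogous ester
Conditions: Bu3SnH, AIBN (cat.), toluene, 110 °C
Reagents that add atoms: none
Why: Barton–McCombie deoxygenation, in which the stannyl radical adds to the thiocarbonyl group, the C3–O bond fragments and the secondary radical abstracts hydrogen from Bu3SnH.

**Step 13**
Reactants: 18 C3-deoxy vinylogous ester
Product: 20 acetoxy enone alcohol, via allylic alcohol 19 (not isolated)
Conditions: NaBH4, CeCl3·7H2O, MeOH, 0 °C; then 2 M HCl, THF, rt
Reagents that add atoms: water, O
Why: Luche 1,2-reduction of the vinylogous ester followed by Stork–Danheiser-type hydrolysis, in which acid ionises the allylic C6 hydroxyl to the methoxy-stabilised cation and water converts it into the 6-en-8-one; the same acid cleaves the dioxolane and the silyl ether, and C5 is not involved.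

**Step 14**
Reactants: 20 acetoxy enone alcohol
Product: 21 diacetate
Conditions: Ac2O, pyridine, DMAP (cat.), CH2Cl2, rt
Reagents that add atoms: acetic anhydride, CC(=O)OC(C)=O
Why: Acetylation of the primary C18 alcohol installs the acetate of the target before the base-free final steps.

**Step 15**
Reactants: 21 diacetate
Product: 22 enone diketone
Conditions: SmI2 (2.5 equiv), THF/MeOH, −78 °C
Reagents that add atoms: none
Why: Reductive cleavage of an α-acyloxy ketone by SmI2, in which two single-electron transfers expel the C9 acetate and methanol protonates the samarium dienolate at C9 anti to the C10 methyl, giving the equatorial side chain (cis to C20), which is also the thermodynamic epimer; the primary acetate and the methyl ketone do not react at this temperature.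

**Step 16**
Reactants: 22 enone diketone
Product: 23 keto enoate
Conditions: (MeO)2P(O)CH2CO2Me, NaH, THF, 0 °C → rt
Reagents that add atoms: trimethyl phosphonoacetate, COC(=O)CP(=O)(OC)OC
Why: Horner–Wadsworth–Emmons olefination of the unhindered methyl ketone (the hindered, conjugated C8 ketone should not react), with the E isomer expected to predominate and the minor Z isomer removed by chromatography.

**Step 17**
Reactants: 23 keto enoate
Product: 24 target
Conditions: Zn, CH2Br2, TiCl4, THF/CH2Cl2, 0 °C → rt
Reagents that add atoms: dibromomethane, BrCBr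
Why: Takai–Lombardo methylenation, in which the non-basic zinc–titanium methylene reagent converts the hindered enone carbonyl into the exocyclic alkene without touching the two esters or epimerising C9, giving the 6,8(17)-diene.

**Compound list**
1 | 2-methoxy-6-methylphenol | COc1cccc(C)c1O | starting material
2 | 2-methoxy-6-methyl-1,4-benzoquinone | COC1=CC(=O)C=C(C)C1=O | intermediate
3 | pent-1-en-3-one (ethyl vinyl ketone) | CCC(=O)C=C | starting material
4 | (Z)-3-(tert-butyldimethylsilyloxy)penta-1,3-diene | C=C/C(O[Si](C)(C)C(C)(C)C)=C/C | intermediate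
5 | cis-fused cycloadduct, (4aS,5R,8aR)-6-(tert-butyldimethylsilyloxy)-2-methoxy-5,8a-dimethyl-4a,5,8,8a-tetrahydronaphthalene-1,4-dione; labdane numbering: 2-ene with 3-OTBS, 4-methyl, 6,9-dioxo, 7-ene with 8-OMe; H4, H5 and C20 all cis | COC1=CC(=O)[C@H]2[C@@H](C)C(O[Si](C)(C)C(C)(C)C)=CC[C@@]2(C)C1=O | intermediate
6 | trans-fused ene-dione, the (4aR,5R,8aR) C5 epimer of 5 (H5 trans to C20, C4 methyl trans to C20) | COC1=CC(=O)[C@@H]2[C@@H](C)C(O[Si](C)(C)C(C)(C)C)=CC[C@@]2(C)C1=O | intermediate
7 | 2-(2-bromoethyl)-2-methyl-1,3-dioxolane | CC1(CCBr)OCCO1 | starting material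
8 | Grignard reagent, [2-(2-methyl-1,3-dioxolan-2-yl)ethyl]magnesium bromide | CC1(CC[Mg]Br)OCCO1 | intermediate
9 | magnesium alkoxide: 6 with C9 carrying OMgBr (cis to C20) and the 2-(2-methyl-1,3-dioxolan-2-yl)ethyl chain (trans to C20) | COC1=CC(=O)[C@@H]2[C@@H](C)C(O[Si](C)(C)C(C)(C)C)=CC[C@@]2(C)[C@@]1(O[Mg]Br)CCC1(C)OCCO1 | intermediate
10 | C9 tertiary acetate: as 9 with OAc on C9; ring A 2-ene silyl enol ether, 6-oxo, 7-ene with 8-OMe | COC1=CC(=O)[C@@H]2[C@@H](C)C(O[Si](C)(C)C(C)(C)C)=CC[C@@]2(C)[C@@]1(OC(C)=O)CCC1(C)OCCO1 | intermediate
11 | ring A enone: 10 with C1=C2–C3=O in place of the silyl enol ether (H4 cis to C20) | COC1=CC(=O)[C@@H]2[C@@H](C)C(=O)C=C[C@@]2(C)[C@@]1(OC(C)=O)CCC1(C)OCCO1 | intermediate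
12 | lithium dienolate of 11 (C1=C2, C3(OLi)=C4) | COC1=CC(=O)[C@@H]2C(C)=C(O[Li])C=C[C@@]2(C)[C@@]1(OC(C)=O)CCC1(C)OCCO1 | intermediate
13 | C4 hydroxymethyl enone: 11 with C4 bearing CH2OH (C18, trans to C20) and CH3 (cis to C20) | COC1=CC(=O)[C@@H]2[C@@](C)(CO)C(=O)C=C[C@@]2(C)[C@@]1(OC(C)=O)CCC1(C)OCCO1 | intermediate
14 | C18 silyl ether: tert-butyldimethylsilyl ether of 13 | COC1=CC(=O)[C@@H]2[C@@](C)(CO[Si](C)(C)C(C)(C)C)C(=O)C=C[C@@]2(C)[C@@]1(OC(C)=O)CCC1(C)OCCO1 | intermediate
15 | saturated C3 ketone: 14 with C1–C2 single bond | COC1=CC(=O)[C@@H]2[C@@](C)(CO[Si](C)(C)C(C)(C)C)C(=O)CC[C@@]2(C)[C@@]1(OC(C)=O)CCC1(C)OCCO1 | intermediate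
16 | C3 alcohol: 15 with C3–OH (equatorial, cis to C20) | COC1=CC(=O)[C@@H]2[C@@](C)(CO[Si](C)(C)C(C)(C)C)[C@H](O)CC[C@@]2(C)[C@@]1(OC(C)=O)CCC1(C)OCCO1 | intermediate
17 | C3 imidazolylthiocarbonate: O-(imidazol-1-ylthiocarbonyl) derivative of 16 | COC1=CC(=O)[C@@H]2[C@@](C)(CO[Si](C)(C)C(C)(C)C)[C@H](OC(=S)n3ccnc3)CC[C@@]2(C)[C@@]1(OC(C)=O)CCC1(C)OCCO1 | intermediate
18 | C3-deoxy vinylogous ester: 17 with CH2 at C3 | COC1=CC(=O)[C@@H]2[C@@](C)(CO[Si](C)(C)C(C)(C)C)CCC[C@@]2(C)[C@@]1(OC(C)=O)CCC1(C)OCCO1 | intermediate
19 | allylic alcohol: 18 with C6–OH in place of C6=O (C6 configuration not controlled) | COC1=CC(O)[C@@H]2[C@@](C)(CO[Si](C)(C)C(C)(C)C)CCC[C@@]2(C)[C@@]1(OC(C)=O)CCC1(C)OCCO1 | intermediate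
20 | acetoxy enone alcohol: trans-fused 6-en-8-one with C9(OAc)(3-oxobutyl), C4(CH3)(CH2OH) | O=C1C=C[C@@H]2[C@@](C)(CO)CCC[C@@]2(C)[C@@]1(OC(C)=O)CCC(C)=O | intermediate
21 | diacetate: 18-O-acetate of 20 | O=C1C=C[C@@H]2[C@@](C)(COC(C)=O)CCC[C@@]2(C)[C@@]1(OC(C)=O)CCC(C)=O | intermediate
22 | enone diketone: 21 with H on C9 (H9 trans, 3-oxobutyl chain cis to C20) | O=C1C=C[C@@H]2[C@@](C)(COC(C)=O)CCC[C@@]2(C)[C@@H]1CCC(C)=O | intermediate
23 | keto enoate: 22 with the chain ketone converted into (E)-C(CH3)=CH–CO2CH3 | O=C1C=C[C@@H]2[C@@](C)(COC(C)=O)CCC[C@@]2(C)[C@@H]1CC/C(C)=C/C(=O)OC | intermediate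
24 | methyl (2E)-5-[(1R,4aS,5S,8aS)-5-(acetoxymethyl)-5,8a-dimethyl-2-methylidene-1,2,4a,5,6,7,8,8a-octahydronaphthalen-1-yl]-3-methylpent-2-enoate | C=C1C=C[C@@H]2[C@@](C)(COC(C)=O)CCC[C@@]2(C)[C@@H]1CC/C(C)=C/C(=O)OC | target

**Step count and weak points**
Total: 17 steps. Longest linear sequence: 16 steps (1 → 2 → 5 → … → 24; diene 4 and bromide 7 enter convergently).

Step 3 (key cycloaddition). What may go wrong: poor face selectivity, erosion of regiocontrol if part of the reaction runs through a monodentate complex at the more basic C6-type carbonyl, and Lewis-acid-induced loss of the silyl group from the diene. Fallback, from 2 and 4, returning at 6: the cycloaddition is run without any Lewis acid (toluene, 40 °C). The intrinsic polarisation of the quinone (C9 carbonyl the more electron-poor) should give the same constitution as a racemate, i.e. 5 together with ent-5 F1. Treatment as in step 4 gives 6 together with ent-6 F2. Preparative chromatography on a cellulose tris(3,5-dimethylphenylcarbamate) phase then delivers 6. This replaces asymmetric catalysis by racemic synthesis and resolution.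

Step 4 (C5 epimerisation). What may go wrong: an unfavourable position of the cis/trans equilibrium, because the pseudo-equatorial C4 methyl of the trans isomer lies next to the C6 carbonyl, so that inversion stays incomplete.

Step 7 (C4 hydroxymethylation). What may go wrong: competing deprotonation at C5 with loss of the trans fusion, retro-aldol loss of formaldehyde on warming, and attack on the face syn to the C10 methyl. Fallback, from 11, returning at 13: Me3SiOTf and Et3N (CH2Cl2, 0 °C) enolise only the ketone and give the trimethylsilyl dienol ether F3. Aqueous formaldehyde with Sc(OTf)3 (cat.) in THF/H2O at rt (Mukaiyama aldol in water) hydroxymethylates C4 under non-basic conditions, with the same steric bias, to give 13.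

**Further compounds**
F1 | step 3 | ent-5, enantiomer of the cis-fused cycloadduct | COC1=CC(=O)[C@@H]2[C@H](C)C(O[Si](C)(C)C(C)(C)C)=CC[C@]2(C)C1=O
F2 | step 3 | ent-6, enantiomer of the trans-fused ene-dione | COC1=CC(=O)[C@H]2[C@H](C)C(O[Si](C)(C)C(C)(C)C)=CC[C@]2(C)C1=O
F3 | step 7 | trimethylsilyl dienol ether of 11 (C1=C2, C3(OSiMe3)=C4) | COC1=CC(=O)[C@@H]2C(C)=C(O[Si](C)(C)C)C=C[C@@]2(C)[C@@]1(OC(C)=O)CCC1(C)OCCO1
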